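**Retrosynthetic overview**

1. The strategy rests on the free 2'-OH of ring B lying ortho to C1'. Once deprotonated it turns C3, the benzylic carbon on C1', into the exocyclic carbon of a ring-B ortho-quinone methide. The chain C3–C2–O1–C8a–C4a holds that acceptor within six-ring reach of a ring-A aldehyde carbon, which becomes C4.
2. Key disconnection C3–C4: carbene-catalysed intramolecular acyl-anion (Stetter-type) addition onto the methide, released from a 2-(1-tosylalkyl)phenol. Ring C closes as the racemic isoflavanone and is aromatised afterwards (Saegusa–Ito), followed by fluoride and hydrogenolysis.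
3. C1'–C3 disconnection: three-component condensation of ring-B phenol 13, aryloxyacetaldehyde 5 and p-toluenesulfinic acid.
4. Ring A comes from 2,4,6-trihydroxybenzaldehyde (dibenzylation, then O-alkylation with bromoacetaldehyde diethyl acetal, which supplies C2 and C3). Ring B comes from 3,4-dimethoxyphenol (ortho-lithiation/prenylation between the two oxygens, then Markovnikov hydration).
5. Ring order: rings A and B are bought; ring C is the only ring formed (step 10).

Key step: step 10

Remark: isoflavone numbering is used (O1, C2, C3, C4, C4a–C8a; ring B C1'–C6'). The target is achiral, and C3 of the isoflavanone intermediates is racemic and is removed in step 12.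

**Route**

Step 1
Reactants: 1 2,4,6-trihydroxybenzaldehyde
Product: 2 2,4-bis(benzyloxy)-6-hydroxybenzaldehyde
Conditions: BnBr (2.05 equiv), K2CO3 (2.1 equiv), DMF, 0 °C → rt
Reagents that add atoms: benzyl bromide, BrCc1ccccc1
Why: Williamson etherification under stoichiometric control should benzylate the 4-OH and one ortho OH, while the remaining ortho OH stays free because it is held in the hydrogen bond to the formyl group and is the least nucleophilic.

Step 2
Reactants: 2 2,4-bis(benzyloxy)-6-hydroxybenzaldehyde; 3 2-bromo-1,1-diethoxyethane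
Product: 4 2,4-bis(benzyloxy)-6-(2,2-diethoxyethoxy)benzaldehyde
Conditions: K2CO3, KI (cat.), DMF, 110 °C
Reagents that add atoms: none
Why: Williamson O-alkylation of the chelated phenoxide by the primary bromide (iodide catalysis, heat) attaches the two carbons that become C2 and C3 as a base-stable acetal.

Step 3
Reactants: 4 2,4-bis(benzyloxy)-6-(2,2-diethoxyethoxy)benzaldehyde
Product: 5 2-[3,5-bis(benzyloxy)-2-formylphenoxy]acetaldehyde
Conditions: TFA/H2O (1:1), CHCl3, 0 °C → rt; crude product used at once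
Reagents that add atoms: water, O
Why: Acid-catalysed acetal hydrolysis unmasks the aliphatic aldehyde, and short exposure at low temperature should avoid aldol condensation onto the deactivated, doubly ortho-alkoxylated aryl aldehyde.

Step 4
Reactants: 6 3,4-dimethoxyphenol
Product: 7 1,2-dimethoxy-4-(methoxymethoxy)benzene
Conditions: MOMCl, i-Pr2NEt, CH2Cl2, 0 °C → rt
Reagents that add atoms: chloromethyl methyl ether, COCCl
Why: Standard MOM protection of the phenol, which also installs the directing group for the ortho-lithiation.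

Step 5
Reactants: 7 1,2-dimethoxy-4-(methoxymethoxy)benzene; 8 1-bromo-3-methylbut-2-ene
Product: 10 1,2-dimethoxy-4-(methoxymethoxy)-3-(3-methylbut-2-en-1-yl)benzene, via aryllithium 9 (not isolated)
Conditions: n-BuLi, THF, 0 °C; then CuBr·SMe2 (10 mol %), 8, −78 °C → rt
Reagents that add atoms: none
Why: Directed ortho-metalation should occur at the position flanked by the MOM ether and the neighbouring methoxy group (cooperative directing groups), and copper-catalysed allylic substitution of the aryllithium at the primary carbon of prenyl bromide gives the linear prenyl arene.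

Step 6
Reactants: 10 1,2-dimethoxy-4-(methoxymethoxy)-3-(3-methylbut-2-en-1-yl)benzene
Product: 11 4-[2,3-dimethoxy-6-(methoxymethoxy)phenyl]-2-methylbutan-2-ol
Conditions: Co(acac)2 (20 mol %), PhSiH3, O2 (1 atm), THF, rt
Reagents that add atoms: dioxygen, O=O
Why: Mukaiyama hydration (hydrogen-atom transfer from a cobalt hydride, oxygen trapping of the tertiary radical, silane reduction of the peroxide) gives the Markovnikov tertiary alcohol without acid that could attack the MOM ether.

Step 7
Reactants: 11 4-[2,3-dimethoxy-6-(methoxymethoxy)phenyl]-2-methylbutan-2-ol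
Product: 12 tert-butyl({4-[2,3-dimethoxy-6-(methoxymethoxy)phenyl]-2-methylbutan-2-yl}oxy)dimethylsilane
Conditions: TBSOTf, 2,6-lutidine, CH2Cl2, −78 → 0 °C
Reagents that add atoms: tert-butyldimethylsilyl trifluoromethanesulfonate, CC(C)(C)[Si](C)(C)OS(=O)(=O)C(F)(F)F
Why: Silyl triflate silylation of the hindered tertiary alcohol; the tertiary TBS ether blocks ionisation of this carbon, which would otherwise close a 2,2-dimethylchroman onto the neighbouring phenol in the later acidic steps.

Step 8
Reactants: 12 tert-butyl({4-[2,3-dimethoxy-6-(methoxymethoxy)phenyl]-2-methylbutan-2-yl}oxy)dimethylsilane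
Product: 13 2-{3-[(tert-butyldimethylsilyl)oxy]-3-methylbutyl}-3,4-dimethoxyphenol
Conditions: ZnBr2 (1 equiv), n-PrSH (2 equiv), CH2Cl2, 0 °C, 10–15 min
Reagents that add atoms: none
Why: Soft Lewis acid/thiol cleavage of the aryl MOM acetal is fast at 0 °C and should leave the tertiary silyl ether in place.

Step 9
Reactants: 13 2-{3-[(tert-butyldimethylsilyl)oxy]-3-methylbutyl}-3,4-dimethoxyphenol; 5 2-[3,5-bis(benzyloxy)-2-formylphenoxy]acetaldehyde; 14 sodium p-toluenesulfinate
Product: 15 racemic 2,4-bis(benzyloxy)-6-{2-[3-(3-{[tert-butyl(dimethyl)silyl]oxy}-3-methylbutyl)-2-hydroxy-4,5-dimethoxyphenyl]-2-tosylethoxy}benzaldehyde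
Conditions: 14 (1.5 equiv), aq. HCl (1.5 equiv, liberates p-TolSO2H in the flask), CH2Cl2/H2O, 0 °C → rt
Reagents that add atoms: none
Why: Three-component sulfonylalkylation (Friedel–Crafts hydroxyalkylation of the activated phenol by the more electrophilic aliphatic aldehyde at its only free ortho position, then capture of the benzylic cation/quinone methide by sulfinate) is known for sesamol- and naphthol-type phenols, whose oxygenation pattern ring B shares; the new carbon is racemic.

Step 10
Reactants: 15 racemic 2,4-bis(benzyloxy)-6-{2-[3-(3-{[tert-butyl(dimethyl)silyl]oxy}-3-methylbutyl)-2-hydroxy-4,5-dimethoxyphenyl]-2-tosylethoxy}benzaldehyde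
Product: 17 racemic 5,7-bis(benzyloxy)-3-[3-(3-{[tert-butyl(dimethyl)silyl]oxy}-3-methylbutyl)-2-hydroxy-4,5-dimethoxyphenyl]chroman-4-one, via ortho-quinone methide 16 (not isolated)
Conditions: 3-benzyl-4,5-dimethylthiazolium chloride (20 mol %), Cs2CO3 (2 equiv), THF (0.02 M), rt → 45 °C, argon
Reagents that add atoms: none
Why: Proposed new method: Cs2CO3 deprotonates the 2'-phenol and the phenoxide expels p-toluenesulfinate by 1,4-elimination to give ortho-quinone methide 16, while the thiazol-2-ylidene adds to the ring-A aldehyde and proton transfer gives the Breslow intermediate, whose nucleophilic carbon (future C4) attacks the exocyclic methide carbon (future C3); re-aromatisation of ring B to the 2'-phenoxide drives the addition, and collapse of the tetrahedral adduct releases the carbene and the C4 ketone. The closest known reaction types are carbene-catalysed acylation of ortho-quinone methides generated in situ from 2-(1-tosylalkyl)phenols or ortho-silyloxybenzyl halides and the intramolecular Stetter closure of salicylaldehyde-derived substrates to chroman-4-ones; the two have not been shown combined in one substrate. Ring C closes in a 6-exo-trig mode (C4–C4a–C8a–O1–C2–C3, the C3=C1' double bond being exocyclic to the new ring). The new C3 stereocentre is formed racemic under the achiral carbene and needs no control, since step 12 removes it. The step needs C–C bond formation to outrun addition of phenoxide, sulfinate or carbene to the methide and tautomerisation of the methide to the 2-vinylphenol; this should be secured by the six-membered intramolecular delivery, the reversibility of the hetero-additions (sulfone 15 itself is a reservoir for 16), the slow release of 16 by a heterogeneous carbonate at high dilution, and the 4'- and 5'-methoxy groups, which make 16 a stabilised, sesamol-type methide.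

Step 11
Reactants: 17 racemic 5,7-bis(benzyloxy)-3-[3-(3-{[tert-butyl(dimethyl)silyl]oxy}-3-methylbutyl)-2-hydroxy-4,5-dimethoxyphenyl]chroman-4-one
Product: 18 racemic 5,7-bis(benzyloxy)-3-[2-{[tert-butyl(dimethyl)silyl]oxy}-3-(3-{[tert-butyl(dimethyl)silyl]oxy}-3-methylbutyl)-4,5-dimethoxyphenyl]chroman-4-one
Conditions: TBSCl, imidazole, DMAP (cat.), DMF, rt → 40 °C
Reagents that add atoms: tert-butyldimethylsilyl chloride, CC(C)(C)[Si](C)(C)Cl
Why: Imidazole-promoted silylation of the 2'-phenol prevents oxidation of this para-methoxyphenol and oxidative cyclisation of the 2'-oxygen onto C2 during the dehydrogenation.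

Step 12
Reactants: 18 racemic 5,7-bis(benzyloxy)-3-[2-{[tert-butyl(dimethyl)silyl]oxy}-3-(3-{[tert-butyl(dimethyl)silyl]oxy}-3-methylbutyl)-4,5-dimethoxyphenyl]chroman-4-one
Product: 20 5,7-bis(benzyloxy)-3-[2-{[tert-butyl(dimethyl)silyl]oxy}-3-(3-{[tert-butyl(dimethyl)silyl]oxy}-3-methylbutyl)-4,5-dimethoxyphenyl]-4H-chromen-4-one, via trimethylsilyl enol ether 19 (not isolated)
Conditions: TMSOTf, Et3N, CH2Cl2, 0 °C; concentrate; then Pd(OAc)2 (1.1 equiv), MeCN, rt
Reagents that add atoms: none
Why: Soft enolisation gives the only possible (C3=C4) silyl enol ether without the free enolate that could open ring C by β-elimination, and Saegusa–Ito oxidation (palladium enolate, β-hydride elimination from C2) gives the chromone and erases the C3 stereocentre.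

Step 13
Reactants: 20 5,7-bis(benzyloxy)-3-[2-{[tert-butyl(dimethyl)silyl]oxy}-3-(3-{[tert-butyl(dimethyl)silyl]oxy}-3-methylbutyl)-4,5-dimethoxyphenyl]-4H-chromen-4-one
Product: 21 5,7-bis(benzyloxy)-3-[2-hydroxy-3-(3-hydroxy-3-methylbutyl)-4,5-dimethoxyphenyl]-4H-chromen-4-one
Conditions: TBAF (5 equiv), THF, rt → 50 °C; aqueous work-up
Reagents that add atoms: none
Why: Fluoride should cleave the aryl silyl ether at once and the tertiary alkyl silyl ether on warming, under non-acidic conditions that cannot ionise the tertiary alcohol.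

Step 14
Reactants: 21 5,7-bis(benzyloxy)-3-[2-hydroxy-3-(3-hydroxy-3-methylbutyl)-4,5-dimethoxyphenyl]-4H-chromen-4-one
Product: 22 5,7-dihydroxy-3-[2-hydroxy-3-(3-hydroxy-3-methylbutyl)-4,5-dimethoxyphenyl]-4H-chromen-4-one (CNP0192638.0)
Conditions: H2 (1 atm), 10% Pd/C, EtOAc/MeOH, rt; stopped when both benzyl groups are gone
Reagents that add atoms: none
Why: Hydrogenolysis of the two aryl benzyl ethers over palladium is much faster than reduction of the chromone C2=C3 bond, so the reaction can be stopped after debenzylation.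

**Compound list**

1 | 2,4,6-trihydroxybenzaldehyde | O=Cc1c(O)cc(O)cc1O | starting material
2 | 2,4-bis(benzyloxy)-6-hydroxybenzaldehyde | O=Cc1c(O)cc(OCc2ccccc2)cc1OCc1ccccc1 | intermediate
3 | 2-bromo-1,1-diethoxyethane (bromoacetaldehyde diethyl acetal) | CCOC(CBr)OCC | starting material
4 | 2,4-bis(benzyloxy)-6-(2,2-diethoxyethoxy)benzaldehyde | CCOC(COc1cc(OCc2ccccc2)cc(OCc2ccccc2)c1C=O)OCC | intermediate
5 | 2-[3,5-bis(benzyloxy)-2-formylphenoxy]acetaldehyde | O=CCOc1cc(OCc2ccccc2)cc(OCc2ccccc2)c1C=O | intermediate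
6 | 3,4-dimethoxyphenol | COc1ccc(O)cc1OC | starting material
7 | 1,2-dimethoxy-4-(methoxymethoxy)benzene | COCOc1ccc(OC)c(OC)c1 | intermediate
8 | 1-bromo-3-methylbut-2-ene (prenyl bromide) | CC(C)=CCBr | starting material
9 | [2,3-dimethoxy-6-(methoxymethoxy)phenyl]lithium | [Li]c1c(OCOC)ccc(OC)c1OC | intermediate
10 | 1,2-dimethoxy-4-(methoxymethoxy)-3-(3-methylbut-2-en-1-yl)benzene | COCOc1ccc(OC)c(OC)c1CC=C(C)C | intermediate
11 | 4-[2,3-dimethoxy-6-(methoxymethoxy)phenyl]-2-methylbutan-2-ol | COCOc1ccc(OC)c(OC)c1CCC(C)(C)O | intermediate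
12 | tert-butyl({4-[2,3-dimethoxy-6-(methoxymethoxy)phenyl]-2-methylbutan-2-yl}oxy)dimethylsilane | COCOc1ccc(OC)c(OC)c1CCC(C)(C)O[Si](C)(C)C(C)(C)C | intermediate
13 | 2-{3-[(tert-butyldimethylsilyl)oxy]-3-methylbutyl}-3,4-dimethoxyphenol | COc1ccc(O)c(CCC(C)(C)O[Si](C)(C)C(C)(C)C)c1OC | intermediate
14 | sodium p-toluenesulfinate | Cc1ccc(S(=O)[O-])cc1.[Na+] | starting material
15 | racemic 2,4-bis(benzyloxy)-6-{2-[3-(3-{[tert-butyl(dimethyl)silyl]oxy}-3-methylbutyl)-2-hydroxy-4,5-dimethoxyphenyl]-2-tosylethoxy}benzaldehyde | O=Cc1c(OCc2ccccc2)cc(OCc2ccccc2)cc1OCC(c1cc(OC)c(OC)c(CCC(C)(C)O[Si](C)(C)C(C)(C)C)c1O)S(=O)(=O)c1ccc(C)cc1 | intermediate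
16 | ring-B ortho-quinone methide, 2,4-bis(benzyloxy)-6-{2-[5-(3-{[tert-butyl(dimethyl)silyl]oxy}-3-methylbutyl)-3,4-dimethoxy-6-oxocyclohexa-2,4-dien-1-ylidene]ethoxy}benzaldehyde (alkene geometry not defined) | O=Cc1c(OCc2ccccc2)cc(OCc2ccccc2)cc1OCC=C1C=C(OC)C(OC)=C(CCC(C)(C)O[Si](C)(C)C(C)(C)C)C1=O | intermediate
17 | racemic 5,7-bis(benzyloxy)-3-[3-(3-{[tert-butyl(dimethyl)silyl]oxy}-3-methylbutyl)-2-hydroxy-4,5-dimethoxyphenyl]chroman-4-one | COc1cc(C2COc3cc(OCc4ccccc4)cc(OCc4ccccc4)c3C2=O)c(O)c(CCC(C)(C)O[Si](C)(C)C(C)(C)C)c1OC | intermediate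
18 | racemic 5,7-bis(benzyloxy)-3-[2-{[tert-butyl(dimethyl)silyl]oxy}-3-(3-{[tert-butyl(dimethyl)silyl]oxy}-3-methylbutyl)-4,5-dimethoxyphenyl]chroman-4-one | COc1cc(C2COc3cc(OCc4ccccc4)cc(OCc4ccccc4)c3C2=O)c(O[Si](C)(C)C(C)(C)C)c(CCC(C)(C)O[Si](C)(C)C(C)(C)C)c1OC | intermediate
19 | 5,7-bis(benzyloxy)-3-[2-{[tert-butyl(dimethyl)silyl]oxy}-3-(3-{[tert-butyl(dimethyl)silyl]oxy}-3-methylbutyl)-4,5-dimethoxyphenyl]-4-[(trimethylsilyl)oxy]-2H-chromene | COc1cc(C2=C(O[Si](C)(C)C)c3c(OCc4ccccc4)cc(OCc4ccccc4)cc3OC2)c(O[Si](C)(C)C(C)(C)C)c(CCC(C)(C)O[Si](C)(C)C(C)(C)C)c1OC | intermediate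
20 | 5,7-bis(benzyloxy)-3-[2-{[tert-butyl(dimethyl)silyl]oxy}-3-(3-{[tert-butyl(dimethyl)silyl]oxy}-3-methylbutyl)-4,5-dimethoxyphenyl]-4H-chromen-4-one | COc1cc(-c2coc3cc(OCc4ccccc4)cc(OCc4ccccc4)c3c2=O)c(O[Si](C)(C)C(C)(C)C)c(CCC(C)(C)O[Si](C)(C)C(C)(C)C)c1OC | intermediate
21 | 5,7-bis(benzyloxy)-3-[2-hydroxy-3-(3-hydroxy-3-methylbutyl)-4,5-dimethoxyphenyl]-4H-chromen-4-one | COc1cc(-c2coc3cc(OCc4ccccc4)cc(OCc4ccccc4)c3c2=O)c(O)c(CCC(C)(C)O)c1OC | intermediate
22 | 5,7-dihydroxy-3-[2-hydroxy-3-(3-hydroxy-3-methylbutyl)-4,5-dimethoxyphenyl]-4H-chromen-4-one | COc1cc(-c2coc3cc(O)cc(O)c3c2=O)c(O)c(CCC(C)(C)O)c1OC | target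

**Step count**

Total: 14 steps. Longest linear sequence: 11 steps (from 3,4-dimethoxyphenol 6: steps 4–14). The ring-A branch (steps 1–3) joins at step 9.

**Steps most likely to fail**

1. Step 10 (key step). What may go wrong: slow formation of the Breslow intermediate at the electron-rich aldehyde flanked by two ortho alkoxy groups, so that the quinone methide is consumed first by tautomerisation to the 2-vinylphenol enol ether, by oligomerisation or by capture of the carbene.
Fallback (known chemistry; sets out from 12, comes back at 21): the C3–C1' bond is made by Suzuki–Miyaura coupling instead. n-BuLi (THF, 0 °C) should lithiate 12 at the free position ortho to the MOM ether to give aryllithium F1, which is quenched with 2-isopropoxy-4,4,5,5-tetramethyl-1,3,2-dioxaborolane to give pinacol boronate F2. Purchased 1-[2,4-bis(benzyloxy)-6-hydroxyphenyl]ethanone F3 is heated with N,N-dimethylformamide dimethyl acetal to give enaminone F4, and I2 in CHCl3 cyclises this to 5,7-bis(benzyloxy)-3-iodochromen-4-one F5. Coupling of F2 and F5 (Pd(dppf)Cl2, K3PO4, dioxane/H2O, 80 °C) should give MOM-protected isoflavone F6. ZnBr2/n-PrSH then frees the 2'-phenol to give isoflavone F7, and TBAF as in step 13 gives 21.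

2. Step 9. What may go wrong: acid-promoted side reactions compete with the desired ortho-hydroxyalkylation, namely intramolecular aldol condensation between the two aldehyde groups of 5 toward a benzofuran, attack of the phenol on the aryl aldehyde, a second arylation of the benzylic cation, and loss of the tertiary silyl ether followed by chroman closure.
Fallback (sets out from 13 and 5, comes back at 15): the C–C bond is formed outside the acidic medium. EtMgBr (Et2O, then exchange to CH2Cl2) converts 13 into bromomagnesium phenoxide F8, which should add ortho-specifically through its magnesium chelate to the aliphatic aldehyde of 5 (CH2Cl2, rt; Casiraghi hydroxyalkylation) to give benzylic alcohol F9. Brief treatment with p-TolSO2H in CH2Cl2 at rt then exchanges the benzylic hydroxyl for the sulfonyl group through the same benzylic cation/quinone methide and gives 15.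

3. Step 12. What may go wrong: incomplete formation of the crowded tetrasubstituted silyl enol ether (peri 5-benzyloxy group, ortho-substituted 3-aryl group), or slow palladium enolate formation and β-hydride elimination, so that protodesilylation returns ketone 18.
Fallback (sets out from 18, comes back at 20): direct dehydrogenation of the ketone with DDQ in dioxane at reflux (hydride abstraction from the enol tautomer), the classical isoflavanone-to-isoflavone oxidation, which needs neither the silyl enol ether nor palladium; no new compound is formed.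

**Further compounds**

F1 | step 10 | [3-(3-{[tert-butyl(dimethyl)silyl]oxy}-3-methylbutyl)-4,5-dimethoxy-2-(methoxymethoxy)phenyl]lithium | [Li]c1cc(OC)c(OC)c(CCC(C)(C)O[Si](C)(C)C(C)(C)C)c1OCOC
F2 | step 10 | 2-[3-(3-{[tert-butyl(dimethyl)silyl]oxy}-3-methylbutyl)-4,5-dimethoxy-2-(methoxymethoxy)phenyl]-4,4,5,5-tetramethyl-1,3,2-dioxaborolane | COCOc1c(B2OC(C)(C)C(C)(C)O2)cc(OC)c(OC)c1CCC(C)(C)O[Si](C)(C)C(C)(C)C
F3 | step 10 | 1-[2,4-bis(benzyloxy)-6-hydroxyphenyl]ethanone (purchased) | CC(=O)c1c(O)cc(OCc2ccccc2)cc1OCc1ccccc1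
F4 | step 10 | (E)-1-[2,4-bis(benzyloxy)-6-hydroxyphenyl]-3-(dimethylamino)prop-2-en-1-one | CN(C)/C=C/C(=O)c1c(O)cc(OCc2ccccc2)cc1OCc1ccccc1
F5 | step 10 | 5,7-bis(benzyloxy)-3-iodo-4H-chromen-4-one | O=c1c(I)coc2cc(OCc3ccccc3)cc(OCc3ccccc3)c12
F6 | step 10 | 5,7-bis(benzyloxy)-3-[3-(3-{[tert-butyl(dimethyl)silyl]oxy}-3-methylbutyl)-4,5-dimethoxy-2-(methoxymethoxy)phenyl]-4H-chromen-4-one | COCOc1c(-c2coc3cc(OCc4ccccc4)cc(OCc4ccccc4)c3c2=O)cc(OC)c(OC)c1CCC(C)(C)O[Si](C)(C)C(C)(C)C
F7 | step 10 | 5,7-bis(benzyloxy)-3-[3-(3-{[tert-butyl(dimethyl)silyl]oxy}-3-methylbutyl)-2-hydroxy-4,5-dimethoxyphenyl]-4H-chromen-4-one | COc1cc(-c2coc3cc(OCc4ccccc4)cc(OCc4ccccc4)c3c2=O)c(O)c(CCC(C)(C)O[Si](C)(C)C(C)(C)C)c1OC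
F8 | step 9 | bromomagnesium 2-{3-[(tert-butyldimethylsilyl)oxy]-3-methylbutyl}-3,4-dimethoxyphenoxide | COc1ccc(O[Mg]Br)c(CCC(C)(C)O[Si](C)(C)C(C)(C)C)c1OC
F9 | step 9 | racemic 2,4-bis(benzyloxy)-6-{2-[3-(3-{[tert-butyl(dimethyl)silyl]oxy}-3-methylbutyl)-2-hydroxy-4,5-dimethoxyphenyl]-2-hydroxyethoxy}benzaldehyde | O=Cc1c(OCc2ccccc2)cc(OCc2ccccc2)cc1OCC(O)c1cc(OC)c(OC)c(CCC(C)(C)O[Si](C)(C)C(C)(C)C)c1O
F0 | step 12 | none | none
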